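**Retrosynthetic overview**
- The route rests on C4 of the oxolane ring (O1, C2 aryl, C3 CH2OH, C4, C5). C4 is a carbinol carbon carrying OH and two CH2 arms, C5 (bonded to O1) and the benzylic CH2. C4, its oxygen and both arms are taken from oxetan-3-one, and the arms are told apart only when the ring closes.
- Last disconnections: the O-benzyl and O-silyl groups, then the benzylic CH2–aryl bond (aryl Grignard reagent on a spiro-epoxide at C4 made from the C4 glycol).
- Key disconnection: O1–C5, formed when the C2 hydroxyl opens the oxetane under chiral phosphoric acid catalysis. This closes the oxolane and fixes C4.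
- Precursor: C3–C4 bond by an anti-selective Fráter–Seebach aldol of an (R)-β-hydroxy ester dianion with oxetan-3-one. The C2 carbinol comes from Noyori transfer hydrogenation of the β-keto ester.
- Ring order: the oxolane (step 6) is the only ring built; a transient spiro-oxirane (step 7) is opened again in step 9. Both benzene rings and the oxetane are bought.

Key step: step 6

Numbering remark: oxolane atoms are numbered O1, C2 (catechol aryl), C3 (CH2O arm), C4 (tertiary carbinol), C5 in the text and in the names of all oxolanes. The target is (2R,3R,4R), with aryl, CH2OH and the C4 hydroxyl on one face and the benzyl group on the other.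

Assumption: the (R)-enantiomer of TRIP is taken as the matched catalyst for 7. If the pairing proves mismatched, the (S)-acid takes its place with nothing else changed.

**Step 1**
Reactants: 1 1-[3,4-bis(benzyloxy)phenyl]ethanone
Product: 2 ethyl 3-[3,4-bis(benzyloxy)phenyl]-3-oxopropanoate
Conditions: NaH (2.5 equiv), (EtO)2CO (3 equiv), THF, reflux; aq HCl work-up
Reagents that add atoms: diethyl carbonate, CCOC(=O)OCC
Why: Claisen condensation of the ketone sodium enolate with diethyl carbonate, driven to completion by deprotonation of the β-keto ester; no stereocentre is formed.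

**Step 2**
Reactants: 2 ethyl 3-[3,4-bis(benzyloxy)phenyl]-3-oxopropanoate
Product: 3 ethyl (3R)-3-[3,4-bis(benzyloxy)phenyl]-3-hydroxypropanoate
Conditions: RuCl[(R,R)-TsDPEN](p-cymene) (1 mol %), HCO2H/Et3N (5:2), DMF, 40 °C
Reagents that add atoms: none
Why: Noyori asymmetric transfer hydrogenation delivers hydride through a six-membered Ru–H/N–H transition state with an arene CH/π contact, so the (R,R)-ligand should give the (R)-carbinol (the future C2), following the usual sense for aryl ketones; ester and benzyl ethers are untouched.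

**Step 3**
Reactants: 3 ethyl (3R)-3-[3,4-bis(benzyloxy)phenyl]-3-hydroxypropanoate; 4 oxetan-3-one
Product: 5 ethyl (2R,3R)-3-[3,4-bis(benzyloxy)phenyl]-3-hydroxy-2-(3-hydroxyoxetan-3-yl)propanoate (anti)
Conditions: LiN(iPr)2 (2.2 equiv), THF, −78 → −30 °C; then 4 (1.3 equiv), −78 °C; AcOH quench at −78 °C
Reagents that add atoms: none
Why: Fráter–Seebach dianion aldol: the dilithio alkoxide–enolate is a six-membered lithium chelate that the ketone should approach on the face opposite the aryl group, which sets C3 anti to the C2 carbinol; oxetan-3-one is symmetric, strained and reactive, so no other stereocentre arises.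

**Step 4**
Reactants: 5 ethyl (2R,3R)-3-[3,4-bis(benzyloxy)phenyl]-3-hydroxy-2-(3-hydroxyoxetan-3-yl)propanoate
Product: 6 (1R,2R)-1-[3,4-bis(benzyloxy)phenyl]-2-(3-hydroxyoxetan-3-yl)propane-1,3-diol
Conditions: LiBH4 (3 equiv), THF/MeOH, 0 °C → rt
Reagents that add atoms: none
Why: Chemoselective hydride reduction of the ester by LiBH4, helped by the neighbouring alkoxides; oxetane, benzyl ethers and both stereocentres are not affected.

**Step 5**
Reactants: 6 (1R,2R)-1-[3,4-bis(benzyloxy)phenyl]-2-(3-hydroxyoxetan-3-yl)propane-1,3-diol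
Product: 7 (1R,2R)-1-[3,4-bis(benzyloxy)phenyl]-3-{[tert-butyl(dimethyl)silyl]oxy}-2-(3-hydroxyoxetan-3-yl)propan-1-ol
Conditions: TBSCl (1.05 equiv), imidazole, CH2Cl2, −20 → 0 °C
Reagents that add atoms: tert-butyldimethylsilyl chloride, CC(C)(C)[Si](C)(C)Cl
Why: Sterically controlled silylation of the primary hydroxyl over the secondary benzylic and tertiary ones; this removes the only other hydroxyl that could open the oxetane through a five-membered transition state.

**Step 6**
Reactants: 7 (1R,2R)-1-[3,4-bis(benzyloxy)phenyl]-3-{[tert-butyl(dimethyl)silyl]oxy}-2-(3-hydroxyoxetan-3-yl)propan-1-ol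
Product: 8 (2R,3R,4S)-2-[3,4-bis(benzyloxy)phenyl]-3-({[tert-butyl(dimethyl)silyl]oxy}methyl)-4-(hydroxymethyl)oxolan-4-ol
Conditions: (R)-TRIP [3,3'-bis(2,4,6-triisopropylphenyl)-1,1'-binaphthyl-2,2'-diyl hydrogen phosphate] (10 mol %), PhMe (0.02 M), 0 °C → rt
Reagents that add atoms: none
Why: The phosphoric acid hydrogen-bonds through P–OH to the oxetane oxygen and through P=O to the C2 hydroxyl, and the C2 oxygen then displaces the oxetane oxygen at one ring CH2 in an SN2 opening driven by release of the four-membered ring strain, forming O1–C5 and freeing the other arm as CH2OH. The closest known reaction type is the chiral phosphoric acid-catalysed intramolecular desymmetrising opening of 3,3-disubstituted oxetanes by a pendant hydroxyl. The oxolane closes in the 5-exo-tet mode (O, C2, C3, C4 and the attacked CH2), which the two-carbon tether between the hydroxyl and the oxetane carbon allows. C4 is never ionised, so its configuration (OH cis to the C3 arm, CH2OH trans) is fixed only by which of the two diastereotopic CH2 groups becomes C5; the chiral pocket of the acid selects it, and the substrate should lean the same way because that transition state keeps the still-tethered CH2–O arm away from the C3 silyloxymethyl group. The step needs chemoselectivity for the C2 hydroxyl, secured by the silyl cap on the primary hydroxyl and by the inability of the tertiary hydroxyl to reach either CH2, and it needs the electron-rich benzylic C2–O bond to stay intact, for which the weak acid, the non-polar solvent and the low temperature are chosen.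

**Step 7**
Reactants: 8 (2R,3R,4S)-2-[3,4-bis(benzyloxy)phenyl]-3-({[tert-butyl(dimethyl)silyl]oxy}methyl)-4-(hydroxymethyl)oxolan-4-ol
Product: 10 (3S,6R,7R)-6-[3,4-bis(benzyloxy)phenyl]-7-({[tert-butyl(dimethyl)silyl]oxy}methyl)-1,5-dioxaspiro[2.4]heptane, via primary tosylate 9 (not isolated)
Conditions: TsCl (1.1 equiv), Et3N, DMAP (cat.), CH2Cl2, 0 °C; then K2CO3, MeOH, rt
Reagents that add atoms: none
Why: Selective sulfonylation of the primary hydroxyl followed by intramolecular Williamson closure (3-exo-tet) by the tertiary alkoxide; the C4–O bond is not broken, so C4 keeps its configuration, with the epoxide oxygen cis to the aryl and silyloxymethyl groups.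

**Step 8**
Reactants: 11 4-bromo-1,2-dimethoxybenzene
Product: 12 3,4-dimethoxyphenylmagnesium bromide (THF solution, used directly)
Conditions: Mg turnings, I2 (cat.), THF, 45 °C
Reagents that add atoms: magnesium, [Mg]
Why: Grignard formation by insertion of magnesium into the aryl C–Br bond; the methoxy groups are compatible.

**Step 9**
Reactants: 10 (3S,6R,7R)-6-[3,4-bis(benzyloxy)phenyl]-7-({[tert-butyl(dimethyl)silyl]oxy}methyl)-1,5-dioxaspiro[2.4]heptane; 12 3,4-dimethoxyphenylmagnesium bromide
Product: 13 (2R,3R,4R)-2-[3,4-bis(benzyloxy)phenyl]-3-({[tert-butyl(dimethyl)silyl]oxy}methyl)-4-[(3,4-dimethoxyphenyl)methyl]oxolan-4-ol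
Conditions: 12 (3 equiv), CuI (10 mol %), THF, −30 → 0 °C; then H2O
Reagents that add atoms: none
Why: Copper-catalysed SN2 opening of the 2,2-disubstituted epoxide by the aryl Grignard reagent (through an arylcuprate) at the unhindered CH2 terminus; C4 is not involved, so its configuration is carried over, and the low temperature should hold back Lewis acid-induced rearrangement.

**Step 10**
Reactants: 13 (2R,3R,4R)-2-[3,4-bis(benzyloxy)phenyl]-3-({[tert-butyl(dimethyl)silyl]oxy}methyl)-4-[(3,4-dimethoxyphenyl)methyl]oxolan-4-ol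
Product: 14 (2R,3R,4R)-2-[3,4-bis(benzyloxy)phenyl]-4-[(3,4-dimethoxyphenyl)methyl]-3-(hydroxymethyl)oxolan-4-ol
Conditions: Bu4NF, THF, 0 °C → rt
Reagents that add atoms: none
Why: Fluoride-mediated desilylation driven by Si–F bond formation; it is done before debenzylation so that the air-sensitive catechol never meets basic fluoride.

**Step 11**
Reactants: 14 (2R,3R,4R)-2-[3,4-bis(benzyloxy)phenyl]-4-[(3,4-dimethoxyphenyl)methyl]-3-(hydroxymethyl)oxolan-4-ol
Product: 15 (2R,3R,4R)-2-(3,4-dihydroxyphenyl)-4-[(3,4-dimethoxyphenyl)methyl]-3-(hydroxymethyl)oxolan-4-ol (CNP0115253.1)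
Conditions: H2 (1 atm), 10% Pd/C, EtOAc/MeOH, rt; stopped when both benzyl ethers are consumed
Reagents that add atoms: none
Why: Heterogeneous palladium-catalysed hydrogenolysis of the two aryl benzyl ethers; under neutral conditions at 1 atm the cyclic benzylic C2–O1 bond should cleave much more slowly and survive if the reaction is not prolonged.

**Compound list**
1 | 1-[3,4-bis(benzyloxy)phenyl]ethanone | CC(=O)c1ccc(OCc2ccccc2)c(OCc3ccccc3)c1 | starting material
2 | ethyl 3-[3,4-bis(benzyloxy)phenyl]-3-oxopropanoate | CCOC(=O)CC(=O)c1ccc(OCc2ccccc2)c(OCc3ccccc3)c1 | intermediate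
3 | ethyl (3R)-3-[3,4-bis(benzyloxy)phenyl]-3-hydroxypropanoate | O[C@@H](c1ccc(OCc2ccccc2)c(OCc3ccccc3)c1)CC(=O)OCC | intermediate
4 | oxetan-3-one | O=C1COC1 | starting material
5 | ethyl (2R,3R)-3-[3,4-bis(benzyloxy)phenyl]-3-hydroxy-2-(3-hydroxyoxetan-3-yl)propanoate | O[C@@H](c1ccc(OCc2ccccc2)c(OCc3ccccc3)c1)[C@@H](C(=O)OCC)C4(O)COC4 | intermediate
6 | (1R,2R)-1-[3,4-bis(benzyloxy)phenyl]-2-(3-hydroxyoxetan-3-yl)propane-1,3-diol | O[C@@H](c1ccc(OCc2ccccc2)c(OCc3ccccc3)c1)[C@@H](CO)C4(O)COC4 | intermediate
7 | (1R,2R)-1-[3,4-bis(benzyloxy)phenyl]-3-{[tert-butyl(dimethyl)silyl]oxy}-2-(3-hydroxyoxetan-3-yl)propan-1-ol | O[C@@H](c1ccc(OCc2ccccc2)c(OCc3ccccc3)c1)[C@@H](CO[Si](C)(C)C(C)(C)C)C4(O)COC4 | intermediate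
8 | (2R,3R,4S)-2-[3,4-bis(benzyloxy)phenyl]-3-({[tert-butyl(dimethyl)silyl]oxy}methyl)-4-(hydroxymethyl)oxolan-4-ol | OC[C@]1(O)CO[C@@H](c2ccc(OCc3ccccc3)c(OCc4ccccc4)c2)[C@H]1CO[Si](C)(C)C(C)(C)C | intermediate
9 | [(2R,3R,4R)-2-[3,4-bis(benzyloxy)phenyl]-3-({[tert-butyl(dimethyl)silyl]oxy}methyl)-4-hydroxyoxolan-4-yl]methyl 4-methylbenzenesulfonate | Cc1ccc(cc1)S(=O)(=O)OC[C@]2(O)CO[C@@H](c3ccc(OCc4ccccc4)c(OCc5ccccc5)c3)[C@H]2CO[Si](C)(C)C(C)(C)C | intermediate
10 | (3S,6R,7R)-6-[3,4-bis(benzyloxy)phenyl]-7-({[tert-butyl(dimethyl)silyl]oxy}methyl)-1,5-dioxaspiro[2.4]heptane (spiro-epoxide at the former C4, epoxide oxygen cis to aryl and silyloxymethyl) | C1O[C@]12CO[C@@H](c3ccc(OCc4ccccc4)c(OCc5ccccc5)c3)[C@H]2CO[Si](C)(C)C(C)(C)C | intermediate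
11 | 4-bromo-1,2-dimethoxybenzene | COc1ccc(Br)cc1OC | starting material
12 | 3,4-dimethoxyphenylmagnesium bromide | COc1ccc([Mg]Br)cc1OC | intermediate
13 | (2R,3R,4R)-2-[3,4-bis(benzyloxy)phenyl]-3-({[tert-butyl(dimethyl)silyl]oxy}methyl)-4-[(3,4-dimethoxyphenyl)methyl]oxolan-4-ol | COc1ccc(C[C@]2(O)CO[C@@H](c3ccc(OCc4ccccc4)c(OCc5ccccc5)c3)[C@H]2CO[Si](C)(C)C(C)(C)C)cc1OC | intermediate
14 | (2R,3R,4R)-2-[3,4-bis(benzyloxy)phenyl]-4-[(3,4-dimethoxyphenyl)methyl]-3-(hydroxymethyl)oxolan-4-ol | COc1ccc(C[C@]2(O)CO[C@@H](c3ccc(OCc4ccccc4)c(OCc5ccccc5)c3)[C@H]2CO)cc1OC | intermediate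
15 | (2R,3R,4R)-2-(3,4-dihydroxyphenyl)-4-[(3,4-dimethoxyphenyl)methyl]-3-(hydroxymethyl)oxolan-4-ol | COc1ccc(C[C@]2(O)CO[C@@H](c3ccc(O)c(O)c3)[C@H]2CO)cc1OC | target

**Step count and risks**
Total steps: 11. Longest linear sequence: 10 steps (steps 1 to 7 and 9 to 11, from 1 to 15); step 8 is a one-step side branch.

Steps most likely to fail:

1. Step 6 (key step). What may go wrong is insufficient discrimination between the two diastereotopic oxetane methylenes if catalyst control is weak or mismatched. The fallback sets out from 8 as the ring closure delivers it, whatever its composition at C4; an achiral acid such as diphenyl phosphate may then serve for the closure. NaIO4 in THF/H2O should cleave the C4 glycol to (2R,3R)-2-[3,4-bis(benzyloxy)phenyl]-3-({[tert-butyl(dimethyl)silyl]oxy}methyl)oxolan-4-one F1, in which C4 is trigonal, so both C4 epimers converge. The ketone is used at once to spare the C3 centre next to the carbonyl. (3,4-Dimethoxyphenyl)methylmagnesium chloride F2 is prepared from 4-(chloromethyl)-1,2-dimethoxybenzene and Mg in THF and added to F1 with anhydrous CeCl3 at −78 °C. It should attack the carbonyl from the face opposite the cis-disposed C2 aryl and C3 silyloxymethyl groups, placing the benzyl group trans and the hydroxyl cis to them. This is tertiary alcohol 13, where the route is rejoined; steps 7 to 9 fall away.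

2. Step 3. What may go wrong is retro-aldol fragmentation of the benzylic lithium alkoxide or reversal of the ketone addition, with loss of material and of anti selectivity at C3. The fallback sets out from 3 and replaces the open-chain dianion by a locked cyclic acetal enolate. LiOH in THF/H2O should give (3R)-3-[3,4-bis(benzyloxy)phenyl]-3-hydroxypropanoic acid F3. TMSCl/Et3N should give its bis-silyl derivative, trimethylsilyl (3R)-3-[3,4-bis(benzyloxy)phenyl]-3-[(trimethylsilyl)oxy]propanoate F4. Pivalaldehyde with catalytic TMSOTf in CH2Cl2 at −78 °C should then close the cis acetal (2S,6R)-6-[3,4-bis(benzyloxy)phenyl]-2-tert-butyl-1,3-dioxan-4-one F5. Its lithium enolate (LiN(iPr)2, THF, −78 °C) should add to 4 on the face opposite the aryl and tert-butyl groups, giving (2S,5R,6R)-6-[3,4-bis(benzyloxy)phenyl]-2-tert-butyl-5-(3-hydroxyoxetan-3-yl)-1,3-dioxan-4-one F6. This has the same anti relationship as 5. LiAlH4 in THF at 0 °C should reduce the acylal to triol 6, where the route is rejoined.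

3. Step 9. What may go wrong is slow substitution at the CH2 next to the fully substituted C4, which lets magnesium halide-promoted rearrangement of the epoxide or halohydrin formation compete. The fallback sets out from 10 and forms the same bond by reductive cross-electrophile coupling instead of organometallic substitution. LiI/AcOH in THF should open the epoxide at the CH2 terminus to (2R,3R,4R)-2-[3,4-bis(benzyloxy)phenyl]-3-({[tert-butyl(dimethyl)silyl]oxy}methyl)-4-(iodomethyl)oxolan-4-ol F7. This primary iodide is then coupled with aryl bromide 11 under nickel catalysis (NiBr2(dme) 10 mol %, 4,4'-di-tert-butyl-2,2'-bipyridine, Zn dust, DMA, rt → 50 °C). The product is 13, where the route is rejoined; step 8 is not needed.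

**Further compounds**
F1 | step 6 | (2R,3R)-2-[3,4-bis(benzyloxy)phenyl]-3-({[tert-butyl(dimethyl)silyl]oxy}methyl)oxolan-4-one | O=C1CO[C@@H](c2ccc(OCc3ccccc3)c(OCc4ccccc4)c2)[C@H]1CO[Si](C)(C)C(C)(C)C
F2 | step 6 | (3,4-dimethoxyphenyl)methylmagnesium chloride | COc1ccc(C[Mg]Cl)cc1OC
F3 | step 3 | (3R)-3-[3,4-bis(benzyloxy)phenyl]-3-hydroxypropanoic acid | O[C@@H](c1ccc(OCc2ccccc2)c(OCc3ccccc3)c1)CC(=O)O
F4 | step 3 | trimethylsilyl (3R)-3-[3,4-bis(benzyloxy)phenyl]-3-[(trimethylsilyl)oxy]propanoate | C[Si](C)(C)O[C@@H](c1ccc(OCc2ccccc2)c(OCc3ccccc3)c1)CC(=O)O[Si](C)(C)C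
F5 | step 3 | (2S,6R)-6-[3,4-bis(benzyloxy)phenyl]-2-tert-butyl-1,3-dioxan-4-one | O=C1C[C@H](c2ccc(OCc3ccccc3)c(OCc4ccccc4)c2)O[C@H](C(C)(C)C)O1
F6 | step 3 | (2S,5R,6R)-6-[3,4-bis(benzyloxy)phenyl]-2-tert-butyl-5-(3-hydroxyoxetan-3-yl)-1,3-dioxan-4-one | O=C1[C@@H](C2(O)COC2)[C@H](c2ccc(OCc3ccccc3)c(OCc4ccccc4)c2)O[C@H](C(C)(C)C)O1
F7 | step 9 | (2R,3R,4R)-2-[3,4-bis(benzyloxy)phenyl]-3-({[tert-butyl(dimethyl)silyl]oxy}methyl)-4-(iodomethyl)oxolan-4-ol | IC[C@]1(O)CO[C@@H](c2ccc(OCc3ccccc3)c(OCc4ccccc4)c2)[C@H]1CO[Si](C)(C)C(C)(C)C
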